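**Plan**

- Cuts: C11=C12 and C11'=C12' (two Horner–Wadsworth–Emmons olefinations on the C10 trienedial), C6–C7 (Sonogashira coupling on an actinol-derived enol triflate), and, in the 7',8'-dihydro half, C10'–C11' with the C9' methyl (carboalumination–hydroxymethylation), the ring alkene C5'=C6' (back to an open-chain 2,7-diketone), C6'–C7' (Grignard reagent on a nitrile), and C1'–C2' and C4'–C5' (two openings of epichlorohydrin).
- Forward order: chlorohydrin → hydroxy nitrile → diketone → ring B by reductive carbonyl coupling (the only ring made in the route) → C15 phosphonate. Ring A is bought as actinol and becomes the enynyl C15 phosphonate. Enynyl phosphonate + trienedial → C25 aldehyde; C25 aldehyde + ring B phosphonate → C40 skeleton; desilylation.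
- Enabling feature: C5'=C6' of ring B is a tetrasubstituted alkene bearing only carbon (the C5' methyl and C4' on one carbon, quaternary C1' and the saturated C7' methylene on the other), and C7'–C8' is saturated. Both alkene carbons can therefore be unconjugated ketone carbonyls of one chain.
- Stereochemistry: C3' from (R)-epichlorohydrin (its C–O bond is never broken); C3 from (4R,6R)-actinol; 9E from the purchased enynol; 9'E from syn-carboalumination; 11E and 11'E from the phosphonate olefinations; the central triene from the trienedial.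

Key step: step 6

Remark: (4R,6R)-actinol and the C10 trienedial are taken as purchasable carotenoid building blocks; positions are given in carotenoid numbering, primed for the 7',8'-dihydro half (ring B).

**Route**

Step 1
Reactants: 1 (R)-epichlorohydrin; 2 isopropenylmagnesium bromide
Product: 3 (2R)-1-chloro-4-methylpent-4-en-2-ol
Conditions: CuI (10 mol %), THF, −40 → −20 °C; cold 1 M HCl
Reagents that add atoms: none
Why: Copper-catalysed Grignard opening of the terminal epoxide at its CH2 carbon (SN2) leaves the C–O bond at the stereocentre intact, so the future C3' is carried over from the chiral pool.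

Step 2
Reactants: 3 (2R)-1-chloro-4-methylpent-4-en-2-ol; 4 isobutyronitrile
Product: 6 (4R)-4-hydroxy-2,2,6-trimethylhept-6-enenitrile, via epoxide 5 (not isolated)
Conditions: LiN(i-Pr)2 (2.3 equiv), 4 (2.3 equiv), THF, −78 °C; then 3, −78 °C → rt; H2O
Reagents that add atoms: none
Why: The lithium alkoxide of 3 closes to the terminal epoxide (intramolecular SN2) and lithiated isobutyronitrile opens it at the CH2 terminus (nitrile-anion epoxide alkylation), which builds quaternary C1' while the carbinol C–O bond and its R configuration are untouched.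

Step 3
Reactants: 6 (4R)-4-hydroxy-2,2,6-trimethylhept-6-enenitrile
Product: 7 (4R)-4-[(tert-butyldimethylsilyl)oxy]-2,2,6-trimethylhept-6-enenitrile
Conditions: TBSCl, imidazole, DMF, rt
Reagents that add atoms: tert-butyldimethylsilyl chloride, CC(C)(C)[Si](C)(C)Cl
Why: Imidazole-promoted silylation of the secondary alcohol gives an ether that should survive the organometallic, oxidative and low-valent-titanium steps that follow.

Step 4
Reactants: 7 (4R)-4-[(tert-butyldimethylsilyl)oxy]-2,2,6-trimethylhept-6-enenitrile; 8 (4-bromobut-1-yn-1-yl)trimethylsilane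
Product: 11 (8R)-8-[(tert-butyldimethylsilyl)oxy]-6,6,10-trimethyl-1-(trimethylsilyl)undec-10-en-1-yn-5-one, via Grignard reagent 9 (not isolated), via magnesium ketimide 10 (not isolated)
Conditions: 8, Mg, THF, 40 °C; then 7, CuBr·SMe2 (5 mol %), THF, reflux; aq AcOH, rt
Reagents that add atoms: water, O
Why: Copper-catalysed addition of a primary Grignard reagent to a non-enolisable tertiary nitrile stops at the N-magnesio ketimine, which mild aqueous acid should hydrolyse to the ketone without loss of the silyl ether.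

Step 5
Reactants: 11 (8R)-8-[(tert-butyldimethylsilyl)oxy]-6,6,10-trimethyl-1-(trimethylsilyl)undec-10-en-1-yn-5-one
Product: 12 (4S)-4-[(tert-butyldimethylsilyl)oxy]-6,6-dimethyl-11-(trimethylsilyl)undec-10-yne-2,7-dione
Conditions: O3, CH2Cl2–MeOH, −78 °C (Sudan Red 7B end point); Me2S, −78 °C → rt
Reagents that add atoms: ozone, [O-][O+]=O
Why: Ozonolysis with reductive work-up cleaves the only alkene, an electron-rich 1,1-disubstituted one, far faster than the silyl-capped alkyne and unmasks the C5' methyl ketone (the descriptor becomes S only because the priorities change).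

Step 6
Reactants: 12 (4S)-4-[(tert-butyldimethylsilyl)oxy]-6,6-dimethyl-11-(trimethylsilyl)undec-10-yne-2,7-dione
Product: 13 tert-butyldimethyl({(1R)-3,5,5-trimethyl-4-[4-(trimethylsilyl)but-3-yn-1-yl]cyclohex-3-en-1-yl}oxy)silane
Conditions: TiCl3(DME)1.5 (10 equiv), Zn–Cu couple (30 equiv), DME, reflux; 12 added over 30 h by syringe pump; aq K2CO3
Reagents that add atoms: none
Why: Zerovalent titanium, generated from TiCl3(DME)1.5 and Zn–Cu, transfers one electron to each ketone of 12; the two titanium-bound ketyls couple between C5' and C6' to a cyclic titanium pinacolate, which is deoxygenated on the titanium surface to the alkene, so the σ and the π component of C5'=C6' are made in one flask. The closest known reaction type is the intramolecular McMurry coupling of 1,6-diketones to 1,2-dialkylcyclohexenes. Ring B closes as a six-membered carbocycle by ketyl–ketyl (pinacol-type) coupling, formally 6-exo with respect to either carbonyl and helped by the gem-dimethyl group at C1'. No stereocentre is formed: the alkene is necessarily cis inside the ring, and C3', set in step 1, is not α to either carbonyl and is not touched. The step needs ring closure to outrun intermolecular coupling (secured by slow addition at high dilution and six-ring formation) and an unambiguous alkene position (secured because the oxygen atoms leave only from the two former carbonyl carbons, with no dehydration that could place the alkene elsewhere). It also needs the β-silyloxy ketone and the alkyne to survive, which the aprotic, non-basic medium, the poor leaving-group ability of the silyl ether and the SiMe3 cap on the internal alkyne should allow.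

Step 7
Reactants: 13 tert-butyldimethyl({(1R)-3,5,5-trimethyl-4-[4-(trimethylsilyl)but-3-yn-1-yl]cyclohex-3-en-1-yl}oxy)silane
Product: 14 {[(1R)-4-(but-3-yn-1-yl)-3,5,5-trimethylcyclohex-3-en-1-yl]oxy}(tert-butyl)dimethylsilane
Conditions: K2CO3 (0.2 equiv), MeOH, rt
Reagents that add atoms: none
Why: Methoxide-mediated protodesilylation cleaves the alkynyl C–Si bond selectively over the hindered secondary silyl ether.

Step 8
Reactants: 14 {[(1R)-4-(but-3-yn-1-yl)-3,5,5-trimethylcyclohex-3-en-1-yl]oxy}(tert-butyl)dimethylsilane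
Product: 17 (2E)-5-[(4R)-4-[(tert-butyldimethylsilyl)oxy]-2,6,6-trimethylcyclohex-1-en-1-yl]-3-methylpent-2-en-1-ol, via alkenylalane 15 (not isolated), via lithium alanate 16 (not isolated)
Conditions: AlMe3 (2.5 equiv), Cp2ZrCl2 (0.25 equiv), CH2Cl2, 0 °C → rt; evaporate; n-BuLi, THF–hexane, −78 °C; (CH2O)n, −78 °C → rt; aq potassium sodium tartrate
Reagents that add atoms: trimethylaluminium, C[Al](C)C; paraformaldehyde (as formaldehyde), C=O
Why: Zirconium-catalysed carboalumination (Negishi carboalumination) adds methyl and aluminium syn across the terminal alkyne with methyl on the internal carbon, and the derived alanate is hydroxymethylated by formaldehyde with retention, which fixes the 9'E trisubstituted alkene.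

Step 9
Reactants: 17 (2E)-5-[(4R)-4-[(tert-butyldimethylsilyl)oxy]-2,6,6-trimethylcyclohex-1-en-1-yl]-3-methylpent-2-en-1-ol
Product: 18 {[(1R)-4-[(3E)-5-bromo-3-methylpent-3-en-1-yl]-3,5,5-trimethylcyclohex-3-en-1-yl]oxy}(tert-butyl)dimethylsilane
Conditions: CBr4, PPh3, CH2Cl2, −20 → 0 °C
Reagents that add atoms: carbon tetrabromide, BrC(Br)(Br)Br
Why: Appel bromination displaces the primary allylic oxyphosphonium by SN2 under neutral conditions, so the alkene geometry and the silyl ether should be kept.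

Step 10
Reactants: 18 {[(1R)-4-[(3E)-5-bromo-3-methylpent-3-en-1-yl]-3,5,5-trimethylcyclohex-3-en-1-yl]oxy}(tert-butyl)dimethylsilane
Product: 19 diethyl {(2E)-5-[(4R)-4-[(tert-butyldimethylsilyl)oxy]-2,6,6-trimethylcyclohex-1-en-1-yl]-3-methylpent-2-en-1-yl}phosphonate
Conditions: P(OEt)3 (neat, 3 equiv), 90 °C
Reagents that add atoms: triethyl phosphite, CCOP(OCC)OCC
Why: Michaelis–Arbuzov reaction of the primary allylic bromide should give the allylic phosphonate at the CH2 carbon without allylic transposition.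

Step 11
Reactants: 20 (4R,6R)-4-hydroxy-2,2,6-trimethylcyclohexan-1-one (actinol)
Product: 21 (4R,6R)-4-[(tert-butyldimethylsilyl)oxy]-2,2,6-trimethylcyclohexan-1-one
Conditions: TBSCl, imidazole, DMF, rt
Reagents that add atoms: tert-butyldimethylsilyl chloride, CC(C)(C)[Si](C)(C)Cl
Why: Imidazole-promoted silylation protects the carbinol that becomes C3 before enolate chemistry.

Step 12
Reactants: 21 (4R,6R)-4-[(tert-butyldimethylsilyl)oxy]-2,2,6-trimethylcyclohexan-1-one
Product: 22 (4R)-4-[(tert-butyldimethylsilyl)oxy]-2,6,6-trimethylcyclohex-1-en-1-yl trifluoromethanesulfonate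
Conditions: LiN(i-Pr)2, THF, −78 °C; PhNTf2, −78 °C → rt
Reagents that add atoms: N-phenylbis(trifluoromethanesulfonimide), O=S(=O)(N(c1ccccc1)S(=O)(=O)C(F)(F)F)C(F)(F)F
Why: The ketone has a single enolisable position, so enolate O-sulfonylation can only give the tetrasubstituted enol triflate; the methyl-bearing stereocentre is erased on purpose and the remote silyloxy stereocentre is unaffected.

Step 13
Reactants: 22 (4R)-4-[(tert-butyldimethylsilyl)oxy]-2,6,6-trimethylcyclohex-1-en-1-yl trifluoromethanesulfonate; 23 (2E)-3-methylpent-2-en-4-yn-1-ol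
Product: 24 (2E)-5-[(4R)-4-[(tert-butyldimethylsilyl)oxy]-2,6,6-trimethylcyclohex-1-en-1-yl]-3-methylpent-2-en-4-yn-1-ol
Conditions: Pd(PPh3)4 (5 mol %), CuI (10 mol %), i-Pr2NH, DMF, rt
Reagents that add atoms: none
Why: Sonogashira coupling of the alkenyl triflate with the terminal alkyne forms C6–C7, with the ring alkene position fixed by the triflate and the 9E geometry brought in with 23.

Step 14
Reactants: 24 (2E)-5-[(4R)-4-[(tert-butyldimethylsilyl)oxy]-2,6,6-trimethylcyclohex-1-en-1-yl]-3-methylpent-2-en-4-yn-1-ol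
Product: 25 {[(1R)-4-[(3E)-5-bromo-3-methylpent-3-en-1-yn-1-yl]-3,5,5-trimethylcyclohex-3-en-1-yl]oxy}(tert-butyl)dimethylsilane
Conditions: CBr4, PPh3, CH2Cl2, −20 °C
Reagents that add atoms: carbon tetrabromide, BrC(Br)(Br)Br
Why: Appel bromination at low temperature converts the primary allylic alcohol to the bromide by SN2 without acid, which should preserve the 9E enyne.

Step 15
Reactants: 25 {[(1R)-4-[(3E)-5-bromo-3-methylpent-3-en-1-yn-1-yl]-3,5,5-trimethylcyclohex-3-en-1-yl]oxy}(tert-butyl)dimethylsilane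
Product: 26 diethyl {(2E)-5-[(4R)-4-[(tert-butyldimethylsilyl)oxy]-2,6,6-trimethylcyclohex-1-en-1-yl]-3-methylpent-2-en-4-yn-1-yl}phosphonate
Conditions: P(OEt)3 (neat, 3 equiv), 80 °C
Reagents that add atoms: triethyl phosphite, CCOP(OCC)OCC
Why: Michaelis–Arbuzov reaction of the primary allylic bromide should give the C15 enynyl phosphonate with the alkene geometry retained.

Step 16
Reactants: 26 diethyl {(2E)-5-[(4R)-4-[(tert-butyldimethylsilyl)oxy]-2,6,6-trimethylcyclohex-1-en-1-yl]-3-methylpent-2-en-4-yn-1-yl}phosphonate; 27 (2E,4E,6E)-2,7-dimethylocta-2,4,6-trienedial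
Product: 28 (2E,4E,6E,8E,10E)-13-[(4R)-4-[(tert-butyldimethylsilyl)oxy]-2,6,6-trimethylcyclohex-1-en-1-yl]-2,7,11-trimethyltrideca-2,4,6,8,10-pentaen-12-ynal
Conditions: NaN(SiMe3)2, THF, −78 °C; anion added to 27 (3 equiv), −78 → 0 °C, dark
Reagents that add atoms: none
Why: Horner–Wadsworth–Emmons olefination of the allylic phosphonate anion with one formyl group of the symmetrical dial (used in excess to favour mono-olefination) should form C11=C12 E-selectively, because the adducts equilibrate before syn-elimination of phosphate.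

Step 17
Reactants: 19 diethyl {(2E)-5-[(4R)-4-[(tert-butyldimethylsilyl)oxy]-2,6,6-trimethylcyclohex-1-en-1-yl]-3-methylpent-2-en-1-yl}phosphonate; 28 the C25 aldehyde of step 16
Product: 29 (3R,3'R)-3,3'-bis[(tert-butyldimethylsilyl)oxy]-7,8-didehydro-7',8'-dihydro-β,β-carotene (all-E)
Conditions: NaN(SiMe3)2, THF, −78 → 0 °C, dark, argon
Reagents that add atoms: none
Why: A second Horner–Wadsworth–Emmons olefination joins the ring B phosphonate to the polyenal and should form C11'=C12' with E selectivity by the same thermodynamic control, completing the C40 chain.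

Step 18
Reactants: 29 (3R,3'R)-3,3'-bis[(tert-butyldimethylsilyl)oxy]-7,8-didehydro-7',8'-dihydro-β,β-carotene
Product: 30 (3R,3'R)-7,8-didehydro-7',8'-dihydro-β,β-carotene-3,3'-diol (all-E), the target
Conditions: Bu4NF, THF, rt, dark, argon; H2O
Reagents that add atoms: none
Why: Fluoride-mediated desilylation cleaves both Si–O bonds without affecting the polyene, the enyne or either carbinol configuration.

**Compound list**

1 | (R)-epichlorohydrin, (2R)-2-(chloromethyl)oxirane | ClC[C@H]1CO1 | starting material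
2 | isopropenylmagnesium bromide | C=C(C)[Mg]Br | starting material
3 | (2R)-1-chloro-4-methylpent-4-en-2-ol | C=C(C)C[C@@H](O)CCl | intermediate
4 | isobutyronitrile | CC(C)C#N | starting material
5 | (2R)-2-(2-methylprop-2-en-1-yl)oxirane (epoxide, not isolated) | C=C(C)C[C@@H]1CO1 | intermediate
6 | (4R)-4-hydroxy-2,2,6-trimethylhept-6-enenitrile | C=C(C)C[C@@H](O)CC(C)(C)C#N | intermediate
7 | (4R)-4-[(tert-butyldimethylsilyl)oxy]-2,2,6-trimethylhept-6-enenitrile | C=C(C)C[C@@H](O[Si](C)(C)C(C)(C)C)CC(C)(C)C#N | intermediate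
8 | (4-bromobut-1-yn-1-yl)trimethylsilane | C[Si](C)(C)C#CCCBr | starting material
9 | [4-(trimethylsilyl)but-3-yn-1-yl]magnesium bromide (Grignard reagent, not isolated) | C[Si](C)(C)C#CCC[Mg]Br | intermediate
10 | N-(bromomagnesio) ketimine of 11 (magnesium ketimide, not isolated) | C=C(C)C[C@@H](O[Si](C)(C)C(C)(C)C)CC(C)(C)C(CCC#C[Si](C)(C)C)=N[Mg]Br | intermediate
11 | (8R)-8-[(tert-butyldimethylsilyl)oxy]-6,6,10-trimethyl-1-(trimethylsilyl)undec-10-en-1-yn-5-one | C=C(C)C[C@@H](O[Si](C)(C)C(C)(C)C)CC(C)(C)C(=O)CCC#C[Si](C)(C)C | intermediate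
12 | (4S)-4-[(tert-butyldimethylsilyl)oxy]-6,6-dimethyl-11-(trimethylsilyl)undec-10-yne-2,7-dione | CC(=O)C[C@@H](O[Si](C)(C)C(C)(C)C)CC(C)(C)C(=O)CCC#C[Si](C)(C)C | intermediate
13 | tert-butyldimethyl({(1R)-3,5,5-trimethyl-4-[4-(trimethylsilyl)but-3-yn-1-yl]cyclohex-3-en-1-yl}oxy)silane | CC1=C(CCC#C[Si](C)(C)C)C(C)(C)C[C@H](O[Si](C)(C)C(C)(C)C)C1 | intermediate
14 | {[(1R)-4-(but-3-yn-1-yl)-3,5,5-trimethylcyclohex-3-en-1-yl]oxy}(tert-butyl)dimethylsilane | CC1=C(CCC#C)C(C)(C)C[C@H](O[Si](C)(C)C(C)(C)C)C1 | intermediate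
15 | dimethyl{(1E)-2-methyl-4-[(4R)-4-[(tert-butyldimethylsilyl)oxy]-2,6,6-trimethylcyclohex-1-en-1-yl]but-1-en-1-yl}alumane (alkenylalane, not isolated) | CC1=C(CC/C(C)=C/[Al](C)C)C(C)(C)C[C@H](O[Si](C)(C)C(C)(C)C)C1 | intermediate
16 | lithium butyl(dimethyl)alkenylaluminate derived from 15 (not isolated) | [Li+].CCCC[Al-](C)(C)/C=C(\C)CCC1=C(C)C[C@@H](O[Si](C)(C)C(C)(C)C)CC1(C)C | intermediate
17 | (2E)-5-[(4R)-4-[(tert-butyldimethylsilyl)oxy]-2,6,6-trimethylcyclohex-1-en-1-yl]-3-methylpent-2-en-1-ol | CC1=C(CC/C(C)=C/CO)C(C)(C)C[C@H](O[Si](C)(C)C(C)(C)C)C1 | intermediate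
18 | {[(1R)-4-[(3E)-5-bromo-3-methylpent-3-en-1-yl]-3,5,5-trimethylcyclohex-3-en-1-yl]oxy}(tert-butyl)dimethylsilane | CC1=C(CC/C(C)=C/CBr)C(C)(C)C[C@H](O[Si](C)(C)C(C)(C)C)C1 | intermediate
19 | diethyl {(2E)-5-[(4R)-4-[(tert-butyldimethylsilyl)oxy]-2,6,6-trimethylcyclohex-1-en-1-yl]-3-methylpent-2-en-1-yl}phosphonate | CCOP(=O)(OCC)C/C=C(\C)CCC1=C(C)C[C@@H](O[Si](C)(C)C(C)(C)C)CC1(C)C | intermediate
20 | (4R,6R)-4-hydroxy-2,2,6-trimethylcyclohexan-1-one (actinol) | C[C@@H]1C[C@@H](O)CC(C)(C)C1=O | starting material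
21 | (4R,6R)-4-[(tert-butyldimethylsilyl)oxy]-2,2,6-trimethylcyclohexan-1-one | C[C@@H]1C[C@@H](O[Si](C)(C)C(C)(C)C)CC(C)(C)C1=O | intermediate
22 | (4R)-4-[(tert-butyldimethylsilyl)oxy]-2,6,6-trimethylcyclohex-1-en-1-yl trifluoromethanesulfonate | CC1=C(OS(=O)(=O)C(F)(F)F)C(C)(C)C[C@H](O[Si](C)(C)C(C)(C)C)C1 | intermediate
23 | (2E)-3-methylpent-2-en-4-yn-1-ol | C#C/C(C)=C/CO | starting material
24 | (2E)-5-[(4R)-4-[(tert-butyldimethylsilyl)oxy]-2,6,6-trimethylcyclohex-1-en-1-yl]-3-methylpent-2-en-4-yn-1-ol | CC1=C(C#C/C(C)=C/CO)C(C)(C)C[C@H](O[Si](C)(C)C(C)(C)C)C1 | intermediate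
25 | {[(1R)-4-[(3E)-5-bromo-3-methylpent-3-en-1-yn-1-yl]-3,5,5-trimethylcyclohex-3-en-1-yl]oxy}(tert-butyl)dimethylsilane | CC1=C(C#C/C(C)=C/CBr)C(C)(C)C[C@H](O[Si](C)(C)C(C)(C)C)C1 | intermediate
26 | diethyl {(2E)-5-[(4R)-4-[(tert-butyldimethylsilyl)oxy]-2,6,6-trimethylcyclohex-1-en-1-yl]-3-methylpent-2-en-4-yn-1-yl}phosphonate | CCOP(=O)(OCC)C/C=C(C)/C#CC1=C(C)C[C@@H](O[Si](C)(C)C(C)(C)C)CC1(C)C | intermediate
27 | (2E,4E,6E)-2,7-dimethylocta-2,4,6-trienedial | O=C/C(C)=C/C=C/C=C(C)/C=O | starting material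
28 | (2E,4E,6E,8E,10E)-13-[(4R)-4-[(tert-butyldimethylsilyl)oxy]-2,6,6-trimethylcyclohex-1-en-1-yl]-2,7,11-trimethyltrideca-2,4,6,8,10-pentaen-12-ynal | CC1=C(C#C/C(C)=C/C=C/C(C)=C/C=C/C=C(C)/C=O)C(C)(C)C[C@H](O[Si](C)(C)C(C)(C)C)C1 | intermediate
29 | (3R,3'R)-3,3'-bis[(tert-butyldimethylsilyl)oxy]-7,8-didehydro-7',8'-dihydro-β,β-carotene (all-E) | CC1=C(C#C/C(C)=C/C=C/C(C)=C/C=C/C=C(C)/C=C/C=C(\C)CCC2=C(C)C[C@@H](O[Si](C)(C)C(C)(C)C)CC2(C)C)C(C)(C)C[C@H](O[Si](C)(C)C(C)(C)C)C1 | intermediate
30 | (3R,3'R)-7,8-didehydro-7',8'-dihydro-β,β-carotene-3,3'-diol (all-E) | CC1=C(C#C/C(C)=C/C=C/C(C)=C/C=C/C=C(C)/C=C/C=C(\C)CCC2=C(C)C[C@@H](O)CC2(C)C)C(C)(C)C[C@H](O)C1 | target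

**Summary**

Total steps: 18. Longest linear sequence: 12 (steps 1–10, 17, 18).

Steps most likely to fail:

1. Step 6. The coupling may stop at the titanium diolate, the β-silyloxy group may be eliminated under the hot Lewis-acidic conditions, or the alkyne may be reduced. The fallback makes the same bond in two stages without hot low-valent titanium; it sets out from 12 and returns at 13. SmI2 (HMPA, t-BuOH, THF, 0 °C → rt) should give the intramolecular pinacol product as the two cis-diols, the cis-diol with both hydroxyls trans to the silyloxy group F1 and the cis-diol with both hydroxyls cis to it F2. 1,1'-Thiocarbonyldiimidazole (DMAP, toluene, reflux) should convert them to the cyclic thionocarbonate F3 and the cyclic thionocarbonate F4. Corey–Winter elimination with 1,3-dimethyl-2-phenyl-1,3,2-diazaphospholidine (THF, 40 °C) takes both to 13, because the syn-elimination removes both new stereocentres.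

2. Step 17. The strongly basic olefination may erode the 9E enyne geometry, give Z alkene at C11'=C12', or degrade the polyenal. The fallback joins C10'–C11' under neutral palladium catalysis with both geometries preset; it sets out from 14 and 28 and returns at 29. Alkyne 14 is carboaluminated as in step 8 and alkenylalane 15 is quenched with I2 (THF, −30 °C) to give the (E)-alkenyl iodide F5. Aldehyde 28 is homologated with Bu3SnCHBr2, CrCl2 and LiI (THF–DMF, rt; Takai–Hodgson stannylolefination) to the (E)-alkenylstannane F6. Stille coupling of the two (Pd2(dba)3, AsPh3, NMP, rt) should give 29.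

3. Step 4. Addition to the neopentyl-type nitrile may stall, the hindered ketimine may resist hydrolysis, or the silyl ether may be lost when the hydrolysis is forced. The fallback reaches the ketone by addition and oxidation; it sets out from 7 and returns at 11. i-Bu2AlH (toluene, −78 °C; aqueous tartrate) reduces the nitrile to the aldehyde F7. Grignard reagent 9 (THF, −78 °C; aq NH4Cl) adds to give the (5R)-carbinol F8 and the (5S)-carbinol F9. Dess–Martin periodinane (NaHCO3, CH2Cl2, rt) oxidises both to 11.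

Further compounds
F1 | step 6 | (5S)-5-[(tert-butyldimethylsilyl)oxy]-1,3,3-trimethyl-2-[4-(trimethylsilyl)but-3-yn-1-yl]cyclohexane-1,2-diol, cis-diol, hydroxyls trans to the silyloxy group | C[C@@]1(O)C[C@@H](O[Si](C)(C)C(C)(C)C)CC(C)(C)[C@@]1(O)CCC#C[Si](C)(C)C
F2 | step 6 | (5S)-5-[(tert-butyldimethylsilyl)oxy]-1,3,3-trimethyl-2-[4-(trimethylsilyl)but-3-yn-1-yl]cyclohexane-1,2-diol, cis-diol, hydroxyls cis to the silyloxy group | C[C@]1(O)C[C@@H](O[Si](C)(C)C(C)(C)C)CC(C)(C)[C@]1(O)CCC#C[Si](C)(C)C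
F3 | step 6 | cyclic thionocarbonate (1,3-dioxolane-2-thione) of F1 | C[C@@]12C[C@@H](O[Si](C)(C)C(C)(C)C)CC(C)(C)[C@]1(CCC#C[Si](C)(C)C)OC(=S)O2
F4 | step 6 | cyclic thionocarbonate (1,3-dioxolane-2-thione) of F2 | C[C@]12C[C@@H](O[Si](C)(C)C(C)(C)C)CC(C)(C)[C@@]1(CCC#C[Si](C)(C)C)OC(=S)O2
F5 | step 17 | {[(1R)-4-[(3E)-4-iodo-3-methylbut-3-en-1-yl]-3,5,5-trimethylcyclohex-3-en-1-yl]oxy}(tert-butyl)dimethylsilane | CC1=C(CC/C(C)=C/I)C(C)(C)C[C@H](O[Si](C)(C)C(C)(C)C)C1
F6 | step 17 | tributyl{(1E,3E,5E,7E,9E,11E)-14-[(4R)-4-[(tert-butyldimethylsilyl)oxy]-2,6,6-trimethylcyclohex-1-en-1-yl]-3,8,12-trimethyltetradeca-1,3,5,7,9,11-hexaen-13-yn-1-yl}stannane | CC1=C(C#C/C(C)=C/C=C/C(C)=C/C=C/C=C(C)/C=C/[Sn](CCCC)(CCCC)CCCC)C(C)(C)C[C@H](O[Si](C)(C)C(C)(C)C)C1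
F7 | step 4 | (4R)-4-[(tert-butyldimethylsilyl)oxy]-2,2,6-trimethylhept-6-enal | C=C(C)C[C@@H](O[Si](C)(C)C(C)(C)C)CC(C)(C)C=O
F8 | step 4 | (5R,8R)-8-[(tert-butyldimethylsilyl)oxy]-6,6,10-trimethyl-1-(trimethylsilyl)undec-10-en-1-yn-5-ol | C=C(C)C[C@@H](O[Si](C)(C)C(C)(C)C)CC(C)(C)[C@H](O)CCC#C[Si](C)(C)C
F9 | step 4 | (5S,8R)-8-[(tert-butyldimethylsilyl)oxy]-6,6,10-trimethyl-1-(trimethylsilyl)undec-10-en-1-yn-5-ol | C=C(C)C[C@@H](O[Si](C)(C)C(C)(C)C)CC(C)(C)[C@@H](O)CCC#C[Si](C)(C)C
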